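**Plan**
- Retrosynthesis: remove the two CHO groups (aryl C–C), open the aryl ether O–C1 to a free phenol and a C1=C10 alkene, take the cyclopropane (C6–C11, C7–C11) back to a C6=C7 alkene, cut C9–C10 and C5–C6 of the seven-membered carbocycle together, and last cut C4–C7′.
- Forward: arene, isobutyl group and cyclopentane are joined first (C7′–C4); the ketone becomes a cyclopentenyl diazoacetate; the seven-membered ring is then closed onto the cyclopentene, followed by the cyclopropane, the C-10 methyl, the oxepane and the two formyl groups.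
- Enabling feature: in the carbocycle C1/C5/C6/C7/C8/C9/C10, C-5 and C-10 are the two neighbours of C-1 and C-6 to C-9 are four contiguous carbons. The ring therefore divides into a vinylcarbenoid (carbene carbon C-10, vinyl group C1=C5 inside the cyclopentene) and a butadiene. An ester on C-10 (later the methyl) and SiMe3 on C-6 (later lost, moving the alkene to C6=C7) are helpers.
- Stereochemistry: C-4 from the (S)-1-phenylethylamine imine; C-7′ from endo addition to the E o-quinone methide; C-5 from catalyst-controlled cyclopropanation relayed through the boat Cope transition state; C-6/C-7 from carbene addition on the face of H-5; C-1 from the tether; C-10 from anti addition across C1=C10.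

Key step: step 10

Assumption: terpenoid carbons carry aromadendrane numbers (C-1 ether carbon, C-4 quaternary carbon bearing benzylic C-7′, C-5 ring-fusion CH, C-6/C-7/C-11 cyclopropane, C-10 the CHMe carbon); the sense of induction of the (S)-1-phenylethylamine imine and, with the fallback diene F5, of Rh2(S-DOSP)4 (DOSP = N-(4-dodecylbenzenesulfonyl)prolinate) is taken from their established selectivity models, and the enantiomeric reagent would be used if the sense proved opposite. The enantiomer of Rh2(DOSP)4 in step 10 is chosen so that cyclopropane 17 is formed.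

Step 1
Reactants: 1 2,4,6-trihydroxybenzaldehyde
Product: 2 2,4-bis(benzyloxy)-6-hydroxybenzaldehyde
Conditions: BnBr (2.1 equiv), K2CO3, DMF, 0 °C to rt
Reagents that add atoms: benzyl bromide BrCc1ccccc1
Why: Williamson etherification in which the 4-OH and one 2-OH are alkylated while the other ortho OH, held in a hydrogen bond to the formyl group, should stay free.

Step 2
Reactants: 2 2,4-bis(benzyloxy)-6-hydroxybenzaldehyde
Product: 3 3,5-bis(benzyloxy)-2-formylphenyl tert-butyl carbonate
Conditions: Boc2O, DMAP (cat.), THF, rt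
Reagents that add atoms: di-tert-butyl dicarbonate CC(C)(C)OC(=O)OC(=O)OC(C)(C)C
Why: DMAP-catalysed O-acylation of the remaining phenol gives the aryl carbonate that later triggers o-quinone methide formation.

Step 3
Reactants: 4 2-methylcyclopentan-1-one; 5 (S)-1-phenylethan-1-amine
Product: 6 (1S)-N-(2-methylcyclopentylidene)-1-phenylethan-1-amine
Conditions: TsOH (cat.), toluene, reflux, Dean–Stark trap
Reagents that add atoms: none
Why: Acid-catalysed ketone–amine condensation with azeotropic removal of water gives the chiral imine, which reacts later through its more substituted secondary enamine tautomer.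

Step 4
Reactants: 3 3,5-bis(benzyloxy)-2-formylphenyl tert-butyl carbonate; 6 (1S)-N-(2-methylcyclopentylidene)-1-phenylethan-1-amine
Product: 10 keto phenol (2R)-2-[(1S)-1-[2,4-bis(benzyloxy)-6-hydroxyphenyl]-3-methylbutyl]-2-methylcyclopentan-1-one, via bromomagnesium carbinolate 7 (not isolated), via o-quinone methide 8 (not isolated), via imine adduct 9 (not isolated)
Conditions: i-BuMgBr, THF, −78 °C; then 6, −78 °C to rt; then aq. AcOH, rt
Reagents that add atoms: isobutylmagnesium bromide CC(C)C[Mg]Br; water O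
Why: Proposed new method: the Grignard reagent adds to the aldehyde, the Boc group migrates to the new alkoxide and is expelled to give E-o-quinone methide 8, whose methide carbon is attacked by the tetrasubstituted secondary enamine tautomer of 6 in a compact aza-ene (endo) transition state with N–H transfer to the quinone oxygen, so that attack anti to the phenyl group of the auxiliary sets C-4 (R) and the endo arrangement of the E methide sets C-7′, and hydrolysis then releases ketone and auxiliary; the closest known reactions are the deracemizing Michael alkylation of 1-phenylethylamine imines of 2-methylcycloalkanones with electron-poor alkenes and the cycloaddition of enamines and enol ethers to o-quinone methides generated in this way.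

Step 5
Reactants: 10 keto phenol
Product: 11 (2R)-2-methyl-2-[(1S)-3-methyl-1-[2,4,6-tris(benzyloxy)phenyl]butyl]cyclopentan-1-one
Conditions: BnBr, K2CO3, DMF, rt
Reagents that add atoms: benzyl bromide BrCc1ccccc1
Why: Williamson etherification of the free phenol (any hemiketal opens under base) gives the tris(benzyl) ether, so that all three phenols can later be unmasked together.

Step 6
Reactants: 11 tris(benzyl) ketone
Product: 12 keto ester methyl 2-[(3R)-3-methyl-3-[(1S)-3-methyl-1-[2,4,6-tris(benzyloxy)phenyl]butyl]-2-oxocyclopentyl]acetate (both C-1 epimers)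
Conditions: LiN(i-Pr)2, THF, −78 °C; BrCH2CO2Me, DMPU, −78 to −20 °C
Reagents that add atoms: methyl bromoacetate COC(=O)CBr
Why: Kinetic enolate alkylation at C-1, the only enolizable position next to the C-5 ketone because C-4 is quaternary, introduces the future C-10 with its ester, and the new C-1 centre is erased in step 7.

Step 7
Reactants: 12 keto ester
Product: 13 enol triflate methyl 2-[(3R)-3-methyl-3-[(1R)-3-methyl-1-[2,4,6-tris(benzyloxy)phenyl]butyl]-2-(trifluoromethanesulfonyloxy)cyclopent-1-en-1-yl]acetate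
Conditions: KN(SiMe3)2, THF, −78 °C; PhNTf2, −78 to 0 °C
Reagents that add atoms: N-phenylbis(trifluoromethanesulfonimide) O=S(=O)(N(c1ccccc1)S(=O)(=O)C(F)(F)F)C(F)(F)F
Why: The ketone enolate, which can form only towards C-1, is trapped on oxygen to give the C5=C1 enol triflate regiospecifically.

Step 8
Reactants: 13 enol triflate
Product: 14 methyl 2-[(3S)-3-methyl-3-[(1R)-3-methyl-1-[2,4,6-tris(benzyloxy)phenyl]butyl]cyclopent-1-en-1-yl]acetate
Conditions: Pd(OAc)2 (cat.), PPh3, HCO2H, Et3N, DMF, 60 °C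
Reagents that add atoms: none
Why: Palladium-catalysed formate reduction of the enol triflate replaces OTf by H and should give the C5(H)=C1 cyclopentene with the ester still out of conjugation.

Step 9
Reactants: 14 cyclopentenyl acetate
Product: 15 vinyldiazoacetate methyl 2-diazo-2-[(3S)-3-methyl-3-[(1R)-3-methyl-1-[2,4,6-tris(benzyloxy)phenyl]butyl]cyclopent-1-en-1-yl]acetate
Conditions: 4-AcNHC6H4SO2N3, DBU, MeCN, 0 °C to rt
Reagents that add atoms: 4-acetamidobenzenesulfonyl azide CC(=O)Nc1ccc(cc1)S(=O)(=O)N=[N+]=[N-]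
Why: Regitz diazo transfer to the doubly activated C-10 methylene (allylic and alpha to the ester) gives the vinyldiazoacetate.

Step 10
Reactants: 15 vinyldiazoacetate; 16 (E)-buta-1,3-dien-1-yl(trimethyl)silane
Product: 18 silylated hydroazulene ester methyl (3R,3aR,4S)-3-methyl-3-[(1R)-3-methyl-1-[2,4,6-tris(benzyloxy)phenyl]butyl]-4-(trimethylsilyl)-1,2,3,3a,4,7-hexahydroazulene-8-carboxylate, via cis-divinylcyclopropane 17 (not isolated)
Conditions: Rh2(DOSP)4 (1 mol %) of the handedness that delivers (1R,2S)-17, 16 (5 equiv), hexanes, −78 °C to rt, then 60 °C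
Reagents that add atoms: none
Why: The rhodium carbenoid formed from 15 by loss of N2 cyclopropanates the unsubstituted vinyl group of 16 (the trans-disubstituted vinylsilane bond is not attacked) with the cyclopentenyl donor group cis to the silylvinyl group, and the resulting cis-divinylcyclopropane 17 undergoes Cope rearrangement through a boat transition state, a formal (4+3) cycloaddition whose closest precedent is the tandem cyclopropanation/Cope rearrangement of cycloalkenyl diazoacetates with 1-substituted butadienes. The seven-membered ring (C1, C5, C6, C7, C8, C9, C10) closes by intermolecular carbenoid addition, which forms C10–C9, and by the concerted [3,3] shift, which forms C5–C6 while the transient cyclopropane bond C10–C8 opens, leaving C1=C10 and C7=C8. Of the new stereocentres, C-6 follows from the E geometry of the vinylsilane (the outside SiMe3 ends cis to C-4) and is erased in step 11, while C-5 follows from which face of the cyclopentene is presented in the boat, and this is fixed by the (1R,2S) configuration of the cyclopropane set by the chiral catalyst. The selectivity needed is C5–C6 bond formation on the cyclopentene face that carries the C-4 methyl, anti to the bulky C-7′ substituent, so catalyst control and substrate bias point the same way; excess diene in a hydrocarbon solvent should keep the carbenoid from inserting into benzylic C–H bonds. The ester makes the carbenoid a donor/acceptor species, then shields C1=C10 from the carbene of step 12, and is reduced to the C-10 methyl in steps 14 and 15.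

Step 11
Reactants: 18 silylated hydroazulene ester
Product: 19 diene ester methyl (3R,3aR)-3-methyl-3-[(1R)-3-methyl-1-[2,4,6-tris(benzyloxy)phenyl]butyl]-1,2,3,3a,6,7-hexahydroazulene-8-carboxylate
Conditions: CF3CO2H, CH2Cl2, 0 °C
Reagents that add atoms: none
Why: Protodesilylation of the allylsilane in the SE2′ sense (protonation at C-8, loss of silicon from C-6) moves the double bond to C6=C7 and removes the C-6 stereocentre.

Step 12
Reactants: 19 diene ester
Product: 20 dibromocyclopropane methyl (1aR,7R,7aR,7bS)-1,1-dibromo-7-methyl-7-[(1R)-3-methyl-1-[2,4,6-tris(benzyloxy)phenyl]butyl]-1a,2,3,5,6,7,7a,7b-octahydro-1H-cyclopropa[e]azulene-4-carboxylate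
Conditions: PhHgCBr3, benzene, 80 °C
Reagents that add atoms: phenyl(tribromomethyl)mercury BrC(Br)(Br)[Hg]c1ccccc1
Why: Dibromocarbene generated thermally under neutral conditions (which spare the doubly allylic H-5) should add to the cis-disubstituted C6=C7 bond, not to the ester-deactivated C1=C10 bond, from the face of H-5 and anti to quaternary C-4, setting C-6 and C-7 with a cis-fused cyclopropane.

Step 13
Reactants: 20 dibromocyclopropane
Product: 22 gem-dimethylcyclopropane ester methyl (1aR,7R,7aR,7bR)-1,1,7-trimethyl-7-[(1R)-3-methyl-1-[2,4,6-tris(benzyloxy)phenyl]butyl]-1a,2,3,5,6,7,7a,7b-octahydro-1H-cyclopropa[e]azulene-4-carboxylate, via cyclopropylcopper 21 (not isolated)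
Conditions: Me2CuLi (5 equiv), Et2O, −15 °C; then MeI, 0 °C
Reagents that add atoms: lithium dimethylcuprate [Li+].C[Cu-]C; iodomethane CI
Why: Bromine–copper exchange with methyl transfer gives the 1-methylcyclopropylcopper species 21, which MeI alkylates, the known gem-dimethylation of dibromocyclopropanes; C-11 ends as CMe2 and is not stereogenic.

Step 14
Reactants: 22 gem-dimethylcyclopropane ester
Product: 23 allylic alcohol [(1aR,7R,7aR,7bR)-1,1,7-trimethyl-7-[(1R)-3-methyl-1-[2,4,6-tris(benzyloxy)phenyl]butyl]-1a,2,3,5,6,7,7a,7b-octahydro-1H-cyclopropa[e]azulen-4-yl]methanol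
Conditions: i-Bu2AlH, CH2Cl2, −78 °C
Reagents that add atoms: none
Why: i-Bu2AlH reduces the conjugated ester in the 1,2 sense to the primary allylic alcohol and should leave cyclopropane and benzyl ethers untouched.

Step 15
Reactants: 23 allylic alcohol
Product: 25 C-10 methyl alkene (1aR,7R,7aR,7bR)-1,1,4,7-tetramethyl-7-[(1R)-3-methyl-1-[2,4,6-tris(benzyloxy)phenyl]butyl]-1a,2,3,5,6,7,7a,7b-octahydro-1H-cyclopropa[e]azulene, via allylic mesylate 24 (not isolated)
Conditions: MsCl, Et3N, CH2Cl2, −20 °C; then LiEt3BH, THF, 0 °C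
Reagents that add atoms: methanesulfonyl chloride CS(=O)(=O)Cl (its atoms stay only in 24)
Why: Mesylation and hydride displacement at the primary allylic carbon (direct SN2, since the SN2′ terminus C-1 is fully substituted) turn the former ester carbon into the C-10 methyl.

Step 16
Reactants: 25 C-10 methyl alkene
Product: 26 triol 2-[(1R)-3-methyl-1-[(1aR,7R,7aR,7bR)-1,1,4,7-tetramethyl-1a,2,3,5,6,7,7a,7b-octahydro-1H-cyclopropa[e]azulen-7-yl]butyl]benzene-1,3,5-triol
Conditions: H2 (1 atm), Pd/C, EtOAc/MeOH, rt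
Reagents that add atoms: none
Why: Hydrogenolysis of the three benzyl ethers frees the phloroglucinol, while the tetrasubstituted C1=C10 alkene and the unactivated cyclopropane are expected to survive at 1 atm.

Step 17
Reactants: 26 triol
Product: 27 bridged aryl ether (the target without its two formyl groups; 1S,4R,5R,6R,7R,10S,7′R)
Conditions: TsOH·H2O (cat.), CH2Cl2, 0 °C to rt
Reagents that add atoms: none
Why: Acid-catalysed intramolecular hydroalkoxylation in which Markovnikov protonation at C-10 gives the tertiary C-1 cation, captured by the ortho phenol held over the five-membered ring by the C4–C7′ bond (seven-membered ether ring, oxygen necessarily cis to C-7′, which fixes C-1), while C-10 should be set by anti addition and by reversible ionization favouring the epimer with the methyl anti to C-5.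

Step 18
Reactants: 27 bridged aryl ether
Product: 29 target CNP0189833.2, via bis(iminium) dichloride 28 (not isolated)
Conditions: POCl3, DMF, MeCN, 0 °C to rt; then H2O, 50 °C
Reagents that add atoms: N,N-dimethylformamide CN(C)C=O; phosphoryl chloride O=P(Cl)(Cl)Cl (chloride counter-ions of 28 only); water O
Why: Twofold Vilsmeier–Haack formylation at the two free ring positions, each ortho or para to a free hydroxyl, followed by hydrolysis of the bis(iminium) salt should give the dialdehyde.

**Compound list**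
1 | 2,4,6-trihydroxybenzaldehyde | O=Cc1c(O)cc(O)cc1O | starting material
2 | 2,4-bis(benzyloxy)-6-hydroxybenzaldehyde | O=Cc1c(O)cc(OCc2ccccc2)cc1OCc1ccccc1 | intermediate
3 | 3,5-bis(benzyloxy)-2-formylphenyl tert-butyl carbonate | O=Cc1c(OC(=O)OC(C)(C)C)cc(OCc2ccccc2)cc1OCc1ccccc1 | intermediate
4 | 2-methylcyclopentan-1-one (racemic) | CC1CCCC1=O | starting material
5 | (S)-1-phenylethan-1-amine | C[C@H](N)c1ccccc1 | starting material
6 | (1S)-N-(2-methylcyclopentylidene)-1-phenylethan-1-amine (ring C-2 epimers interconvert through the enamine) | C[C@H](N=C1CCCC1C)c1ccccc1 | intermediate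
7 | bromomagnesium 1-[2,4-bis(benzyloxy)-6-(tert-butoxycarbonyloxy)phenyl]-3-methylbutan-1-olate | CC(C)CC(O[Mg]Br)c1c(OC(=O)OC(C)(C)C)cc(OCc2ccccc2)cc1OCc1ccccc1 | intermediate
8 | (6E)-3,5-bis(benzyloxy)-6-(3-methylbutylidene)cyclohexa-2,4-dien-1-one | CC(C)C/C=C1/C(=O)C=C(OCc2ccccc2)C=C1OCc1ccccc1 | intermediate
9 | imine adduct: (S)-1-phenylethyl imine of 10, configuration at C-4 and C-7′ as in 10 | CC(C)C[C@@H](c1c(O)cc(OCc2ccccc2)cc1OCc1ccccc1)[C@@]1(C)CCCC1=N[C@@H](C)c1ccccc1 | intermediate
10 | (2R)-2-[(1S)-1-[2,4-bis(benzyloxy)-6-hydroxyphenyl]-3-methylbutyl]-2-methylcyclopentan-1-one (may exist partly as its cyclic hemiketal) | CC(C)C[C@@H](c1c(O)cc(OCc2ccccc2)cc1OCc1ccccc1)[C@@]1(C)CCCC1=O | intermediate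
11 | (2R)-2-methyl-2-[(1S)-3-methyl-1-[2,4,6-tris(benzyloxy)phenyl]butyl]cyclopentan-1-one | CC(C)C[C@@H](c1c(OCc2ccccc2)cc(OCc2ccccc2)cc1OCc1ccccc1)[C@@]1(C)CCCC1=O | intermediate
12 | methyl 2-[(3R)-3-methyl-3-[(1S)-3-methyl-1-[2,4,6-tris(benzyloxy)phenyl]butyl]-2-oxocyclopentyl]acetate (both C-1 epimers) | CC(C)C[C@@H](c1c(OCc2ccccc2)cc(OCc2ccccc2)cc1OCc1ccccc1)[C@@]1(C)CCC(CC(=O)OC)C1=O | intermediate
13 | methyl 2-[(3R)-3-methyl-3-[(1R)-3-methyl-1-[2,4,6-tris(benzyloxy)phenyl]butyl]-2-(trifluoromethanesulfonyloxy)cyclopent-1-en-1-yl]acetate | CC(C)C[C@@H](c1c(OCc2ccccc2)cc(OCc2ccccc2)cc1OCc1ccccc1)[C@@]1(C)CCC(CC(=O)OC)=C1OS(=O)(=O)C(F)(F)F | intermediate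
14 | methyl 2-[(3S)-3-methyl-3-[(1R)-3-methyl-1-[2,4,6-tris(benzyloxy)phenyl]butyl]cyclopent-1-en-1-yl]acetate | CC(C)C[C@@H](c1c(OCc2ccccc2)cc(OCc2ccccc2)cc1OCc1ccccc1)[C@@]1(C)CCC(CC(=O)OC)=C1 | intermediate
15 | methyl 2-diazo-2-[(3S)-3-methyl-3-[(1R)-3-methyl-1-[2,4,6-tris(benzyloxy)phenyl]butyl]cyclopent-1-en-1-yl]acetate | CC(C)C[C@@H](c1c(OCc2ccccc2)cc(OCc2ccccc2)cc1OCc1ccccc1)[C@@]1(C)CCC(C(=[N+]=[N-])C(=O)OC)=C1 | intermediate
16 | (E)-buta-1,3-dien-1-yl(trimethyl)silane | C=C/C=C/[Si](C)(C)C | starting material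
17 | methyl (1R,2S)-1-[(3S)-3-methyl-3-[(1R)-3-methyl-1-[2,4,6-tris(benzyloxy)phenyl]butyl]cyclopent-1-en-1-yl]-2-[(E)-2-(trimethylsilyl)ethenyl]cyclopropane-1-carboxylate | CC(C)C[C@@H](c1c(OCc2ccccc2)cc(OCc2ccccc2)cc1OCc1ccccc1)[C@@]1(C)CCC([C@@]2(C(=O)OC)C[C@H]2/C=C/[Si](C)(C)C)=C1 | intermediate
18 | methyl (3R,3aR,4S)-3-methyl-3-[(1R)-3-methyl-1-[2,4,6-tris(benzyloxy)phenyl]butyl]-4-(trimethylsilyl)-1,2,3,3a,4,7-hexahydroazulene-8-carboxylate | CC(C)C[C@@H](c1c(OCc2ccccc2)cc(OCc2ccccc2)cc1OCc1ccccc1)[C@@]1(C)CCC2=C(C(=O)OC)CC=C[C@H]([Si](C)(C)C)[C@H]12 | intermediate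
19 | methyl (3R,3aR)-3-methyl-3-[(1R)-3-methyl-1-[2,4,6-tris(benzyloxy)phenyl]butyl]-1,2,3,3a,6,7-hexahydroazulene-8-carboxylate | CC(C)C[C@@H](c1c(OCc2ccccc2)cc(OCc2ccccc2)cc1OCc1ccccc1)[C@@]1(C)CCC2=C(C(=O)OC)CCC=C[C@H]12 | intermediate
20 | methyl (1aR,7R,7aR,7bS)-1,1-dibromo-7-methyl-7-[(1R)-3-methyl-1-[2,4,6-tris(benzyloxy)phenyl]butyl]-1a,2,3,5,6,7,7a,7b-octahydro-1H-cyclopropa[e]azulene-4-carboxylate | CC(C)C[C@@H](c1c(OCc2ccccc2)cc(OCc2ccccc2)cc1OCc1ccccc1)[C@@]1(C)CCC2=C(C(=O)OC)CC[C@@H]3[C@H]([C@H]12)C3(Br)Br | intermediate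
21 | (1-methylcyclopropyl)copper species derived from 20 (one Br replaced by CH3, the other by Cu; C-11 configuration undefined) | CC(C)C[C@@H](c1c(OCc2ccccc2)cc(OCc2ccccc2)cc1OCc1ccccc1)[C@@]1(C)CCC2=C(C(=O)OC)CC[C@@H]3[C@H]([C@H]12)C3(C)[Cu] | intermediate
22 | methyl (1aR,7R,7aR,7bR)-1,1,7-trimethyl-7-[(1R)-3-methyl-1-[2,4,6-tris(benzyloxy)phenyl]butyl]-1a,2,3,5,6,7,7a,7b-octahydro-1H-cyclopropa[e]azulene-4-carboxylate | CC(C)C[C@@H](c1c(OCc2ccccc2)cc(OCc2ccccc2)cc1OCc1ccccc1)[C@@]1(C)CCC2=C(C(=O)OC)CC[C@@H]3[C@H]([C@H]12)C3(C)C | intermediate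
23 | [(1aR,7R,7aR,7bR)-1,1,7-trimethyl-7-[(1R)-3-methyl-1-[2,4,6-tris(benzyloxy)phenyl]butyl]-1a,2,3,5,6,7,7a,7b-octahydro-1H-cyclopropa[e]azulen-4-yl]methanol | CC(C)C[C@@H](c1c(OCc2ccccc2)cc(OCc2ccccc2)cc1OCc1ccccc1)[C@@]1(C)CCC2=C(CO)CC[C@@H]3[C@H]([C@H]12)C3(C)C | intermediate
24 | methanesulfonate of 23 | CC(C)C[C@@H](c1c(OCc2ccccc2)cc(OCc2ccccc2)cc1OCc1ccccc1)[C@@]1(C)CCC2=C(COS(C)(=O)=O)CC[C@@H]3[C@H]([C@H]12)C3(C)C | intermediate
25 | (1aR,7R,7aR,7bR)-1,1,4,7-tetramethyl-7-[(1R)-3-methyl-1-[2,4,6-tris(benzyloxy)phenyl]butyl]-1a,2,3,5,6,7,7a,7b-octahydro-1H-cyclopropa[e]azulene | CC(C)C[C@@H](c1c(OCc2ccccc2)cc(OCc2ccccc2)cc1OCc1ccccc1)[C@@]1(C)CCC2=C(C)CC[C@@H]3[C@H]([C@H]12)C3(C)C | intermediate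
26 | 2-[(1R)-3-methyl-1-[(1aR,7R,7aR,7bR)-1,1,4,7-tetramethyl-1a,2,3,5,6,7,7a,7b-octahydro-1H-cyclopropa[e]azulen-7-yl]butyl]benzene-1,3,5-triol | CC(C)C[C@@H](c1c(O)cc(O)cc1O)[C@@]1(C)CCC2=C(C)CC[C@@H]3[C@H]([C@H]12)C3(C)C | intermediate
27 | bridged aryl ether, the target without its two formyl groups (1S,4R,5R,6R,7R,10S,7′R) | CC(C)C[C@H]1c2c(O)cc(O)cc2O[C@]23CC[C@@]1(C)[C@H]2[C@H]1[C@@H](CC[C@@H]3C)C1(C)C | intermediate
28 | bis(dimethyliminium) dichloride of the target dialdehyde | CC(C)C[C@H]1c2c(O)c(C=[N+](C)C)c(O)c(C=[N+](C)C)c2O[C@]23CC[C@@]1(C)[C@H]2[C@H]1[C@@H](CC[C@@H]3C)C1(C)C.[Cl-].[Cl-] | intermediate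
29 | CNP0189833.2 (1S,4R,5R,6R,7R,10S,7′R; aromadendrane numbering) | CC(C)C[C@H]1c2c(O)c(C=O)c(O)c(C=O)c2O[C@]23CC[C@@]1(C)[C@H]2[C@H]1[C@@H](CC[C@@H]3C)C1(C)C | target

Total steps: 18. Longest linear sequence: 17 steps (steps 1, 2 and 4 to 18; step 3 prepares the imine on a side branch).

**Steps most likely to fail**

Step 4 (proposed new method). The auxiliary-bound enamine may not discriminate its two faces well enough towards the very reactive quinone methide, and the endo/E control at the methide carbon may be lost, which would give the C-7′ epimer or material of low enantiomeric purity. The fallback sets out from 3 and 4 and comes back at 11. Ketone 4 is converted (Me3SiCl, Et3N, DMF, 130 °C) into its thermodynamic silyl enol ether 2-methyl-1-(trimethylsilyloxy)cyclopent-1-ene F1, and MeLi in THF turns this into the tetrasubstituted enolate lithium 2-methylcyclopent-1-en-1-olate F2. F2 is added at −78 °C to o-quinone methide 8, generated from 3 and i-BuMgBr as in step 4 (Michael addition of a ketone enolate to an o-quinone methide, known chemistry). This should give racemic keto phenol, that is 10 together with its enantiomer ent-10 F3. Benzylation as in step 5 gives 11 together with its enantiomer ent-11 F4; C-7′ epimers are removed by ordinary chromatography, and the enantiomers are separated by preparative HPLC on a chiral stationary phase to return to 11.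

Step 10. The Cope rearrangement of 17 may be slow because the quaternary C-4 and the SiMe3 group must become cis neighbours, which leaves time for isomerization of the divinylcyclopropane or for carbenoid insertion into benzylic C–H bonds. The fallback sets out from 15 and comes back at 25; it keeps the rhodium chemistry but uses a diene without a terminal substituent and builds the cyclopropane differently.
- Diazo ester 15 reacts with 2-(tert-butyldimethylsilyloxy)buta-1,3-diene F5 under Rh2(S-DOSP)4 catalysis at the electron-rich enol ether double bond to give the siloxy divinylcyclopropane F6, which rearranges to the silyl enol ether hydroazulene ester F7.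
- i-Bu2AlH gives the allylic alcohol F8, and MsCl/Et3N then LiEt3BH give, through the allylic mesylate F9, the C-10 methyl silyl enol ether F10.
- Saegusa–Ito oxidation (Pd(OAc)2, MeCN) gives the cycloheptenone F11.
- Conjugate isopropylidene transfer from diphenylsulfonium isopropylide (from isopropyldiphenylsulfonium tetrafluoroborate and LiN(i-Pr)2, −78 °C), on the face of H-5, gives the gem-dimethylcyclopropyl ketone F12.
- Wolff–Kishner reduction (N2H4·H2O, KOH, diethylene glycol, 130 to 200 °C) through the hydrazone F13 returns 25.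

Step 17. Protonation of C-10 may occur from the wrong face, or a hydride shift from C-5 to the C-1 cation may be followed by opening of the cyclopropylcarbinyl cation before the phenol closes the ring. The fallback sets out from 22 and comes back at 27; it forms O–C1 by conjugate addition instead of through a cation. Hydrogenolysis of 22 (H2, Pd/C) gives the triol ester F14. Base (Cs2CO3, MeCN) induces intramolecular oxa-Michael addition of the ortho phenoxide to C-1 of the enoate, and C-10, now alpha to the ester, is equilibrated to give the bridged ether ester F15. LiAlH4 gives the primary alcohol F16, iodination (I2, PPh3, imidazole) gives the iodide F17, and radical reduction (Bu3SnH, AIBN, toluene, 80 °C) returns 27.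

Further compounds
F1 | step 4 | 2-methyl-1-(trimethylsilyloxy)cyclopent-1-ene | CC1=C(O[Si](C)(C)C)CCC1
F2 | step 4 | lithium 2-methylcyclopent-1-en-1-olate | CC1=C([O-])CCC1.[Li+]
F3 | step 4 | ent-10, (2S)-2-[(1R)-1-[2,4-bis(benzyloxy)-6-hydroxyphenyl]-3-methylbutyl]-2-methylcyclopentan-1-one | CC(C)C[C@H](c1c(O)cc(OCc2ccccc2)cc1OCc1ccccc1)[C@]1(C)CCCC1=O
F4 | step 4 | ent-11, (2S)-2-methyl-2-[(1R)-3-methyl-1-[2,4,6-tris(benzyloxy)phenyl]butyl]cyclopentan-1-one | CC(C)C[C@H](c1c(OCc2ccccc2)cc(OCc2ccccc2)cc1OCc1ccccc1)[C@]1(C)CCCC1=O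
F5 | step 10 | 2-(tert-butyldimethylsilyloxy)buta-1,3-diene | C=CC(=C)O[Si](C)(C)C(C)(C)C
F6 | step 10 | siloxy divinylcyclopropane (cyclopentenyl and vinyl groups cis) | CC(C)C[C@@H](c1c(OCc2ccccc2)cc(OCc2ccccc2)cc1OCc1ccccc1)[C@@]1(C)CCC([C@@]2(C(=O)OC)C[C@@]2(O[Si](C)(C)C(C)(C)C)C=C)=C1
F7 | step 10 | methyl 6-(tert-butyldimethylsilyloxy)-3-methyl-3-[3-methyl-1-[2,4,6-tris(benzyloxy)phenyl]butyl]-1,2,3,3a,4,7-hexahydroazulene-8-carboxylate (C-4, C-5, C-7′ as in 19) | CC(C)C[C@@H](c1c(OCc2ccccc2)cc(OCc2ccccc2)cc1OCc1ccccc1)[C@@]1(C)CCC2=C(C(=O)OC)CC(O[Si](C)(C)C(C)(C)C)=CC[C@H]12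
F8 | step 10 | allylic alcohol from F7 (CO2Me reduced to CH2OH) | CC(C)C[C@@H](c1c(OCc2ccccc2)cc(OCc2ccccc2)cc1OCc1ccccc1)[C@@]1(C)CCC2=C(CO)CC(O[Si](C)(C)C(C)(C)C)=CC[C@H]12
F9 | step 10 | methanesulfonate of F8 | CC(C)C[C@@H](c1c(OCc2ccccc2)cc(OCc2ccccc2)cc1OCc1ccccc1)[C@@]1(C)CCC2=C(COS(C)(=O)=O)CC(O[Si](C)(C)C(C)(C)C)=CC[C@H]12
F10 | step 10 | C-10 methyl silyl enol ether | CC(C)C[C@@H](c1c(OCc2ccccc2)cc(OCc2ccccc2)cc1OCc1ccccc1)[C@@]1(C)CCC2=C(C)CC(O[Si](C)(C)C(C)(C)C)=CC[C@H]12
F11 | step 10 | cycloheptenone (C8 ketone, C6=C7) | CC(C)C[C@@H](c1c(OCc2ccccc2)cc(OCc2ccccc2)cc1OCc1ccccc1)[C@@]1(C)CCC2=C(C)CC(=O)C=C[C@H]12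
F12 | step 10 | gem-dimethylcyclopropyl ketone (C8 ketone; C-6, C-7 as in 25) | CC(C)C[C@@H](c1c(OCc2ccccc2)cc(OCc2ccccc2)cc1OCc1ccccc1)[C@@]1(C)CCC2=C(C)CC(=O)[C@@H]3[C@H]([C@H]12)C3(C)C
F13 | step 10 | hydrazone of F12 | CC(C)C[C@@H](c1c(OCc2ccccc2)cc(OCc2ccccc2)cc1OCc1ccccc1)[C@@]1(C)CCC2=C(C)CC(=NN)[C@@H]3[C@H]([C@H]12)C3(C)C
F14 | step 17 | triol ester (22 without its three benzyl groups) | CC(C)C[C@@H](c1c(O)cc(O)cc1O)[C@@]1(C)CCC2=C(C(=O)OC)CC[C@@H]3[C@H]([C@H]12)C3(C)C
F15 | step 17 | bridged ether ester (27 with CO2Me in place of the C-10 methyl) | CC(C)C[C@H]1c2c(O)cc(O)cc2O[C@]23CC[C@@]1(C)[C@H]2[C@H]1[C@@H](CC[C@@H]3C(=O)OC)C1(C)C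
F16 | step 17 | bridged ether primary alcohol | CC(C)C[C@H]1c2c(O)cc(O)cc2O[C@]23CC[C@@]1(C)[C@H]2[C@H]1[C@@H](CC[C@@H]3CO)C1(C)C
F17 | step 17 | bridged ether primary iodide | CC(C)C[C@H]1c2c(O)cc(O)cc2O[C@]23CC[C@@]1(C)[C@H]2[C@H]1[C@@H](CC[C@@H]3CI)C1(C)C
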